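**Assumptions (one line each)**
- The target has one stereocentre, the carbinol, which is (S) by CIP (priorities OH > butenolide C3 > aryl > H). The exocyclic alkene is (Z), as in the rubrolides.
- Aryl boronic acid 7 and 3,4-dibromofuranone 6 are taken as commercial.
- The chiral-ligand enantiomer in Step 5 is taken to be the one that delivers the (S)-alcohol, to be confirmed by a small ligand screen.

## Retrosynthesis
- Target **1** is disconnected at the carbinol C–C bond by an asymmetric Nozaki–Hiyama–Kishi (NHK) coupling. This gives vinyl bromide **2** (bis-MOM (Z)-3-bromo-rubrolide) and aldehyde **3** (3,5-dibromo-4-methoxybenzaldehyde).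
- The exocyclic (Z)-arylidene of **2** comes from a vinylogous aldol condensation of butenolide **4** with aldehyde **5** (MOM-protected 3-bromo-4-hydroxybenzaldehyde).
- Butenolide **4** comes from selective C4 Suzuki coupling of 3,4-dibromofuranone **6** with boronic acid **7**, then phenol protection.
- The lactone ring is commercial and never assembled. The only new stereocentre is made in the penultimate step.

## Route

**Step 1**
Reactants: **6** 3,4-dibromofuran-2(5H)-one; **7** (3-bromo-4-hydroxyphenyl)boronic acid
Product: **8** 3-bromo-4-(3-bromo-4-hydroxyphenyl)furan-2(5H)-one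
Conditions: Pd(PPh3)4 (5 mol %), Ag2CO3, MeCN, 70 °C
Reagents that add atoms: none
Why: Suzuki–Miyaura coupling occurs selectively at C4–Br, the more electrophilic, vinylogous acyl-bromide position. The C3–Br and the aryl C–Br bonds survive.

**Step 2**
Reactants: **8**; **9** chloromethyl methyl ether
Product: **4** 3-bromo-4-[3-bromo-4-(methoxymethoxy)phenyl]furan-2(5H)-one
Conditions: MOMCl, i-Pr2NEt, CH2Cl2, 0 °C → rt
Reagents that add atoms: MOMCl, COCCl
Why: O-alkylation of the phenol gives a MOM ether that is stable to base, fluoride and low-valent Cr/Ni in the later steps.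

**Step 3**
Reactants: **10** 3-bromo-4-hydroxybenzaldehyde; **9** MOMCl
Product: **5** 3-bromo-4-(methoxymethoxy)benzaldehyde
Conditions: MOMCl, i-Pr2NEt, CH2Cl2, 0 °C → rt
Reagents that add atoms: MOMCl, COCCl
Why: The same phenol protection is needed so the aldehyde is not deactivated as a phenoxide in Step 4.

**Step 4**
Reactants: **4**; **5**
Product: **2** (Z)-3-bromo-4-[3-bromo-4-(MOMO)phenyl]-5-[3-bromo-4-(MOMO)benzylidene]furan-2(5H)-one
Conditions: KF/Al2O3, MeCN, rt, dark
Reagents that add atoms: none (the aldehyde carbon stays in the product, and water is lost)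
Why: The C5 dienolate undergoes aldol addition, then E1cB dehydration (vinylogous Knoevenagel-type condensation). The thermodynamic (Z)-arylidene has the aryl group on the ring-O side, away from the 4-aryl group.

**Step 5**
Reactants: **2**; **3** 3,5-dibromo-4-methoxybenzaldehyde
Product: **11** (S)-carbinol, bis-MOM-protected target
Conditions: CrCl2 (3 equiv), NiCl2 (5 mol %), chiral (R)-sulfonamide ligand (Kishi type, 30 mol %), Et3N, proton sponge, LiCl, MeCN/THF, 0 °C → rt
Reagents that add atoms: none (the aldehyde is a reactant; H comes from aqueous workup)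
Why: This is an asymmetric Ni/Cr NHK coupling. Ni inserts into the reactive α-bromo-enoate C–Br bond (as in the Cr/Ni coupling of α-iodoenones with aldehydes) and transmetalates to a vinyl-chromium species. That species adds to the aldehyde face set by the chiral sulfonamide–Cr complex, giving the secondary alcohol. Aryl C–Br, the MOM ethers and the lactone are untouched.

**Step 6**
Reactants: **11**
Product: **1** target
Conditions: TFA/CH2Cl2 (1:4), 0 °C → rt, 2 h
Reagents that add atoms: none
Why: Acidolysis removes both aryl MOM ethers. The carbinol has no α-hydrogen and no enolisable position, so it cannot racemise by retro-aldol or E1cB. The electron-poor benzylic alcohol does not ionise, and the (Z)-alkene and lactone survive.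

**Checks:** Ring sizes and substituents match the target. The butenolide has a C3 CH(OH)Ar, a C4 3-bromo-4-hydroxyphenyl and a C5 (Z)-3-bromo-4-hydroxybenzylidene. The carbinol aryl is 3,5-dibromo-4-methoxyphenyl. The stereo tag in **11** and **1** is the same as in the target SMILES, and no later step touches the stereocentre.

## Compound list
1 | target: (S)-hydroxy(3,5-dibromo-4-methoxyphenyl)methyl (Z)-rubrolide-type butenolide | COc1c(Br)cc([C@H](O)C2=C(c3ccc(O)c(Br)c3)/C(=C/c3ccc(O)c(Br)c3)OC2=O)cc1Br | target
2 | (Z)-3-bromo-4-[3-bromo-4-(MOMO)phenyl]-5-[3-bromo-4-(MOMO)benzylidene]furan-2(5H)-one | BrC1=C(c2ccc(OCOC)c(Br)c2)/C(=C/c2ccc(OCOC)c(Br)c2)OC1=O | intermediate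
3 | 3,5-dibromo-4-methoxybenzaldehyde | COc1c(Br)cc(C=O)cc1Br | starting material
4 | 3-bromo-4-[3-bromo-4-(MOMO)phenyl]furan-2(5H)-one | O=C1OCC(c2ccc(OCOC)c(Br)c2)=C1Br | intermediate
5 | 3-bromo-4-(methoxymethoxy)benzaldehyde | COCOc1ccc(C=O)cc1Br | intermediate
6 | 3,4-dibromofuran-2(5H)-one | O=C1OCC(Br)=C1Br | starting material
7 | (3-bromo-4-hydroxyphenyl)boronic acid | OB(O)c1ccc(O)c(Br)c1 | starting material
8 | 3-bromo-4-(3-bromo-4-hydroxyphenyl)furan-2(5H)-one | O=C1OCC(c2ccc(O)c(Br)c2)=C1Br | intermediate
9 | chloromethyl methyl ether (MOMCl) | COCCl | reagent (starting material)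
10 | 3-bromo-4-hydroxybenzaldehyde | O=Cc1ccc(O)c(Br)c1 | starting material
11 | (S)-carbinol, bis-MOM-protected target | COc1c(Br)cc([C@H](O)C2=C(c3ccc(OCOC)c(Br)c3)/C(=C/c3ccc(OCOC)c(Br)c3)OC2=O)cc1Br | intermediate

**Total steps:** 6 (Steps 1, 2, 4, 5 and 6 form the main line; Step 3 is a parallel step making aldehyde 5).
**Longest linear sequence:** 5 steps (Suzuki → MOM protection → condensation → NHK → deprotection).

**Three steps most likely to fail**
1. **Step 5, asymmetric NHK.** The vinyl bromide is hindered, Ar–Br insertion or reduction could compete, and the ee is unproven for this substrate.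
   - Fallback: run a racemic Cr/Ni coupling, oxidise the alcohol with DMP to the 3-aroyl ketone, then reduce it with (S)-CBS or Ru-TsDPEN transfer hydrogenation. Alternatively, resolve the racemate by lipase-catalysed acylation.
2. **Step 4, C5 condensation.** Conversion and Z/E ratio may be poor, and alumina/fluoride could cleave or disturb the protecting groups.
   - Fallback: form the silyloxyfuran (TBSOTf, Et3N), do a Mukaiyama vinylogous aldol with **5**, then dehydrate (MsCl, Et3N, then DBU) to the (Z)-alkene.
3. **Step 1, regioselective Suzuki coupling.** C3 coupling, or oligomerisation through the aryl bromide of boronic acid **7**, would compete with the desired C4 coupling.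
   - Fallback: make **8** from 3-bromotetronic acid. Convert it to the 4-triflate (Tf2O, base) and couple it with a MOM-protected 3-bromo-4-hydroxyphenylboronate, which avoids the dibromofuranone's regiochemical problem.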